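I began with the easy step and set two charges side by side. Autumn and midnight each hold 0.10 M of substrate and 0.110 M of coupling partner. I booked one mole of partner per mole of target, so I took the moles of partner charged per mole of substrate, the cover, as my first figure: 1.10. Substrate is the smaller of these two charges, which makes it the limiting reagent of the pair in both flasks, and my ledger caps target at 100% of the substrate charged.

| setting | beta | gamma | autumn | midnight |
|---|---|---|---|---|
| substrate | 0.067 M | 0.10 M | 0.10 M | 0.10 M |
| coupling partner | 0.11 M | 0.22 M | 0.110 M | 0.110 M |
| scavenger | 0.050 M | 0.050 M | 0.0500 M | 0.100 M |
| initiator | 8.5 mM | 8.5 mM | 8.5 mM | 8.5 mM |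
| remark | run made earlier | run made earlier |  |  |
| time |  |  | 15 min | 15 min |

- beta (time / min: substrate / %, target / %): 0.250: 91, 6; 0.500: 93, 10; 1.33: 80, 19; 3.00: 63, 36
- gamma (time / min: substrate / %, target / %): 0.417: 92, 6; 1.00: 80, 14; 2.00: 68, 24; 3.00: 56, 36

(readings scatter by 2 percentage points)

- what has gone from substrate into another species counts as reacted, even if it can come back
- no earlier run changes the charge of scavenger; that part of a forecast is a guess

- part of the substrate that has reacted at the end, autumn
- part of the substrate that has reacted at the end, midnight
- what raising the concentration of scavenger from its lowest to its highest value here does to the part of the substrate that has reacted (changes below 5 percentage points count as none) (no change / it falls / it rises)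

My ledger had three entries. Substrate left and target came first. In the beta run at 3.00 min they stood at 63% and 36%, which nearly closed the books. In the gamma run at 3.00 min they read 56% and 36%, so these readings left a gap of 8 percentage points, which I booked as a third entry for an unseen form. That entry counts as reacted, so I needed only the loss of substrate.

Beta has autumn's partner charge, so I read a fractional loss from it, 0.154 min⁻¹, with the scatter of its reading. Held for 15 min, this gave 90.1% reacted, which, if booked wholly as target, took 81.9% of the partner in my estimate. No earlier run changes the scavenger, so I guessed that it made no entry, and I expected the same figure for midnight and no change.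

The forecast differed from mine on autumn and the trend, with 65% for autumn (range 50% to 90%), 90% for midnight (range 78% to 98%) and the trend it rises, on the guess that “autumn stalls after about 50% conversion”.

Autumn gave 89.9% and midnight 89.6%, so the trend was no change, a shift of −0.35 points. Autumn ended with 0.00854% of its scavenger free, yet its substrate stood at 10%, and midnight's stood at 10%. Autumn's target of 85.4% at 15.0 min, divided by the cover, accounts for 77.6% of the partner, and 22.4% of the partner stood free.

    initiator → 2 initiating radical (k = 0.00397 min⁻¹)
    substrate + initiating radical → capped initiator + first chain carrier (k = 48700 M⁻¹ s⁻¹)
    coupling partner + first chain carrier → target + second chain carrier (k = 69800 M⁻¹ s⁻¹)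
    substrate + second chain carrier → released group + first chain carrier (k = 3.19 × 10⁵ M⁻¹ min⁻¹)
    2 second chain carrier → ended chains (k = 2.40 × 10⁶ M⁻¹ s⁻¹)
    substrate + released group ⇌ idle adduct, settled at all times (K = 15.0 M⁻¹)
    scavenger + released group → scavenged by-product (k = 42.8 M⁻¹ min⁻¹)

A neighbour like autumn but charged with 0.044 M of partner has a cover of 0.440, which caps target at 44.0%. At 15.0 min it held 44.0% target and 0% partner, with 45.2% of its substrate reacted.

The numbers in the tables were generated by integration for an exercise.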